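A ratio runs through this reckoning: the rate of product divided by c(substrate) and by the c(free catalyst) charged.

all flasks: substrate 0.80 M

| flask | coupling partner | free catalyst | remark | time |
|---|---|---|---|---|
| epsilon | 0.43 M | 80 mM | run made earlier |  |
| Thursday's | 0.640 M | 150 mM |  | 2.0 min |
| Tuesday's | 0.640 M | 80 mM |  | 2.0 min |
| Wednesday's | 0.640 M | 25 mM |  | 2.0 min |
| Saturday's | 0.640 M | 50 mM |  | 2.0 min |
| Sunday's | 0.640 M | 40 mM |  | 2.0 min |

- epsilon (time / s: product / %): 10.0: 2.4; 12.0: 4.7; 20.0: 9.2; 25.0: 11.7

(standard deviation of a reading: 0.3 percentage points)

- no earlier run changes the charge of free catalyst; that part of a forecast is a guess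

* ranking by amount of product, in percent of the substrate charged, from high to low, at 2.0 min (Thursday's / Tuesday's / Wednesday's / Saturday's / Sunday's)
* the amount of product, in percent of the substrate charged of the flask you put first, at 2.0 min
* the amount of product, in percent of the substrate charged of the flask you put last, at 2.0 min

I read the substrate remaining as what the product readings leave, and I take the logarithm of its ratio between the first and last epsilon readings. I divide it by the catalyst charge and the time between them, and I read 0.0834 /M/s. I call this reading the turnover constant. With it, I let substrate fall pseudo-first-order, taking c(free catalyst) times the constant as the rate constant. It is a reading, so it carries the scatter of the epsilon readings. The epsilon run has one catalyst charge, so proportionality to catalyst is my assumption.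

Now the books of coupling partner, the limiting reagent: 0.640 M against 0.80 M of substrate. I assume one mole of coupling partner per mole of product, so the ceiling is 80.0%.

Wednesday's, first entry: the constant gives 22.1%, which spends 0.177 M of coupling partner. Second entry: I book 0.463 M as unspent. The two entries sum to the charge by construction, and I book nothing as held on the catalyst.

Thursday's, first entry: 77.7%, which spends 0.622 M. Second entry: I book 0.0181 M as unspent, so my figure sits just under the ceiling.

My ranking follows the catalyst charge.

The forecast gives Thursday's > Tuesday's > Saturday's > Sunday's > Wednesday's, with 61% (50% to 71%) at the top and 28% (18% to 38%) at the bottom. It says “The ranking follows catalyst loading”. My reckoning differs: it is higher at the top and lower at the bottom.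

The flasks give Thursday's > Tuesday's > Saturday's > Sunday's > Wednesday's, with 74.0% for Thursday's and 23.0% for Wednesday's.

    coupling partner + free catalyst ⇌ catalyst intermediate A (K = 130 /M, k = 0.670 /M/s)
    catalyst intermediate A → catalyst intermediate B (k = 14.0 /s)
    substrate + catalyst intermediate B → catalyst intermediate C (k = 0.160 /M/s)
    catalyst intermediate C → by-product + catalyst intermediate D (k = 0.510 /s)
    catalyst intermediate D → free catalyst + product (k = 0.510 /s)

Thursday's stands below my figure, with coupling partner down to 0.882% of its charge at 2.00 min. The main reason that Thursday's holds no more product is the using up of coupling partner: without that using up it gives 86.9%, against 74.0%. In Wednesday's the using up of coupling partner is not what holds product down: 23.6% without it, against 23.0%. I carry the constant to Wednesday's flask read at 5.0 min, where 35% of the coupling partner remains. The constant gives 46.5%, and the flask gives 49.6%.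

The data are simulated with constants of no real substance; noise was put on by code.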